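**Retrosynthetic overview**
- Feature: ring A is a pentasubstituted benzene whose only hydrogen is at C6. Its substituents alternate (acyl carbon on C4a, O on C5, O on C7, prenyl on C8, O1 on C8a). This is the pattern left by a 1,3-dioxygenated diene (C5-C8) on an acetylenic ketone (C4a-C8a).
- Late disconnections: MOM removal, then ring C at O1-C8a (enol O-arylation of a C8a bromide), then C2-C3 (acylation of the ring A methyl ketone enolate with the ring B acid chloride).
- Ring A: Diels-Alder benzannulation forms C8-C8a and C4a-C5. The partners are a prenyl-terminated 1-methoxy-1,3-bis(silyloxy)diene (methyl acetoacetate plus prenyl bromide) and 4-bromobut-3-yn-2-one.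
- Ring B: bought as 5-bromovanillin. Its methyl sits on the wrong oxygen, so it is moved from O3' to O4' by demethylation and selective remethylation. Bromine is exchanged for prenyl and CHO is raised to COCl.
- Ring order: B (purchased), A (step 5), C (step 13).

Key step: step 5

Remark on the chemistry: the silyl enol ether and the ketene acetal end of the diene are drawn with one geometry although mixtures may form. Only the 3Z bond of the diene matters, because all these carbons end up in the arene. Tributyl(3-methylbut-2-enyl)stannane is taken as purchasable.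

**Step 1**
Reactants: 1 methyl acetoacetate; 2 prenyl bromide (1-bromo-3-methylbut-2-ene)
Product: 4 methyl 7-methyl-3-oxooct-6-enoate, via acetoacetate dianion 3 (not isolated)
Conditions: NaH, THF, 0 °C; n-BuLi, 0 °C; 2, 0 °C to rt; then 1 M HCl
Reagents that add atoms: none
Why: γ-Alkylation of a β-keto ester dianion: the doubly deprotonated ester 3 attacks the primary allylic bromide by SN2 only through its more basic terminal carbon, which puts the prenyl unit on the carbon that will become C8.

**Step 2**
Reactants: 4 methyl 7-methyl-3-oxooct-6-enoate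
Product: 5 methyl (Z)-7-methyl-3-(trimethylsilyloxy)octa-2,6-dienoate
Conditions: Me3SiCl, Et3N, toluene, rt, 48 h
Reagents that add atoms: chlorotrimethylsilane, C[Si](C)(C)Cl
Why: Silyl enol ether formation from the strongly enolized β-keto ester with Me3SiCl and Et3N is routine for this class, and the geometry of the new double bond is without consequence because it becomes the central single bond of the diene.

**Step 3**
Reactants: 5 methyl (Z)-7-methyl-3-(trimethylsilyloxy)octa-2,6-dienoate
Product: 7 (1Z,3Z)-1-methoxy-7-methyl-1,3-bis(trimethylsilyloxy)octa-1,3,6-triene, via lithium dienolate 6 (not isolated)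
Conditions: LiN(i-Pr)2, THF, −78 °C; Me3SiCl, −78 °C to rt; hexane, filtration under argon
Reagents that add atoms: chlorotrimethylsilane, C[Si](C)(C)Cl
Why: Kinetic γ-deprotonation of the β-silyloxy enoate gives dienolate 6, whose O-silylation (ketene silyl acetal formation) delivers the 1-alkoxy-1,3-bis(silyloxy)diene, and 4-alkyl members of this family form with the chain cis to the 3-silyloxy group (3Z) to avoid allylic strain.

**Step 4**
Reactants: 8 but-3-yn-2-one
Product: 9 4-bromobut-3-yn-2-one
Conditions: NBS, AgNO3 (10 mol %), acetone, rt, dark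
Reagents that add atoms: N-bromosuccinimide, O=C1CCC(=O)N1Br
Why: AgNO3-catalysed electrophilic bromination of the terminal alkyne C-H with NBS is a standard route to 1-bromoalkynes and leaves the conjugated ketone untouched.

**Step 5**
Reactants: 7 (1Z,3Z)-1-methoxy-7-methyl-1,3-bis(trimethylsilyloxy)octa-1,3,6-triene; 9 4-bromobut-3-yn-2-one
Product: 12 1-[2-bromo-4,6-dihydroxy-3-(3-methylbut-2-enyl)phenyl]ethanone, via cyclohexadiene cycloadduct 10 (not isolated), via aryl silyl ether 11 (not isolated)
Conditions: 7 (1.5 equiv), toluene, −40 °C to rt, then 45 °C, no Lewis acid; then 1 M HCl, THF, 0 °C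
Reagents that add atoms: none
Why: Thermal normal-electron-demand Diels-Alder reaction: both oxygen donors of 7 raise the HOMO coefficient at the prenyl-bearing terminus (future C8), which bonds ahead to the bromine-bearing β-carbon of 9 (future C8a) while the ketene acetal carbon (future C5) closes onto the α-carbon (future C4a), so ring A is closed by a concerted, asynchronous [4+2] cycloaddition to give 10. The closest known reaction type is the cycloaddition of 1-alkoxy-1,3-bis(silyloxy)-1,3-dienes, 4-alkyl members included, to acetylenic esters and ketones with aromatization to resorcinols, and 1-bromoalkynyl carbonyl compounds are established dienophiles whose orientation is set by the carbonyl group. The mixed methyl silyl ketal at C5 of 10 collapses with loss of Me3SiOMe to a cross-conjugated dienone whose doubly allylic C8-H shifts to oxygen, giving phenol 11, and the dilute acid work-up removes the last silyl group. The two stereocentres of 10 (C5 and C8, OMe cis to prenyl by suprafacial addition) are erased on aromatization, so no stereocontrol is needed. The step needs regioselectivity, secured by the matched polarization of the two partners, and an accessible s-cis diene, secured by the 3Z geometry that turns the prenyl chain outward. It also needs retention of bromine, which is helped by the halogen of 10 sitting on an sp2 carbon outside the 1,4-elimination path and by the exclusion of Lewis acids and fluoride, which would favour stepwise Mukaiyama-Michael addition with bromide expulsion.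

**Step 6**
Reactants: 12 1-[2-bromo-4,6-dihydroxy-3-(3-methylbut-2-enyl)phenyl]ethanone
Product: 13 1-[2-bromo-4,6-bis(methoxymethoxy)-3-(3-methylbut-2-enyl)phenyl]ethanone
Conditions: NaH (2.3 equiv), MOMCl (3 equiv), DMF, 0 °C to rt
Reagents that add atoms: chloromethyl methyl ether, COCCl
Why: Williamson-type O-alkylation with MOMCl, in which NaH is used so that the hydrogen-bonded 6-OH is also ionized, caps both phenols so that later only the C8a bromide can become O1 and no phenol can close ring C the wrong way.

**Step 7**
Reactants: 14 5-bromovanillin (3-bromo-4-hydroxy-5-methoxybenzaldehyde)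
Product: 15 3-bromo-4,5-dihydroxybenzaldehyde
Conditions: AlCl3, pyridine, CH2Cl2, reflux; then aq HCl
Reagents that add atoms: none
Why: Lewis acid assisted aryl methyl ether cleavage, in which AlCl3 binds the ortho hydroxy-methoxy pair and pyridine removes the methyl group by SN2, is the established way to the catechol and is needed because 5-bromovanillin carries its methyl on the oxygen that must end as the free 3'-OH.

**Step 8**
Reactants: 15 3-bromo-4,5-dihydroxybenzaldehyde
Product: 16 3-bromo-5-hydroxy-4-methoxybenzaldehyde
Conditions: MeI (1.05 equiv), Li2CO3, DMF, 50 °C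
Reagents that add atoms: iodomethane, CI
Why: Selective Williamson methylation works because the 4-OH, para to the formyl group and ortho to bromine, is clearly the more acidic phenol, so the weak base Li2CO3 ionizes only this one and a single equivalent of MeI sets the 4'-OMe group.

**Step 9**
Reactants: 16 3-bromo-5-hydroxy-4-methoxybenzaldehyde
Product: 17 3-bromo-4-methoxy-5-(methoxymethoxy)benzaldehyde
Conditions: MOMCl, i-Pr2NEt, CH2Cl2, 0 °C to rt
Reagents that add atoms: chloromethyl methyl ether, COCCl
Why: Standard MOM ether formation on the remaining unhindered phenol with an amine base, giving a group that withstands palladium catalysis, chlorite, amide bases and hot carbonate.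

**Step 10**
Reactants: 17 3-bromo-4-methoxy-5-(methoxymethoxy)benzaldehyde; 18 tributyl(3-methylbut-2-enyl)stannane
Product: 19 4-methoxy-3-(methoxymethoxy)-5-(3-methylbut-2-enyl)benzaldehyde
Conditions: Pd(PPh3)4 (5 mol %), DMF, 100 °C
Reagents that add atoms: none
Why: Stille coupling under zerovalent palladium catalysis joins the aryl bromide to the unsubstituted allylic terminus of stannane 18 to give the linear prenyl arene, and the aldehyde and MOM ether are tolerated under these neutral conditions.

**Step 11**
Reactants: 19 4-methoxy-3-(methoxymethoxy)-5-(3-methylbut-2-enyl)benzaldehyde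
Product: 20 4-methoxy-3-(methoxymethoxy)-5-(3-methylbut-2-enyl)benzoic acid
Conditions: NaClO2, NaH2PO4, 2-methylbut-2-ene (30 equiv), t-BuOH/H2O, 0 °C to rt
Reagents that add atoms: sodium chlorite, [Na+].[O-]Cl=O
Why: Pinnick oxidation converts the aldehyde to the acid at buffered pH, the MOM ether survives, and the large excess of 2-methylbut-2-ene intercepts HOCl before it can attack the prenyl double bond or the arene.

**Step 12**
Reactants: 13 1-[2-bromo-4,6-bis(methoxymethoxy)-3-(3-methylbut-2-enyl)phenyl]ethanone; 20 4-methoxy-3-(methoxymethoxy)-5-(3-methylbut-2-enyl)benzoic acid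
Product: 23 1-[2-bromo-4,6-bis(methoxymethoxy)-3-(3-methylbut-2-enyl)phenyl]-3-[4-methoxy-3-(methoxymethoxy)-5-(3-methylbut-2-enyl)phenyl]propane-1,3-dione, via acid chloride 21 (not isolated), via lithium enolate 22 (not isolated)
Conditions: 20, 1-chloro-N,N,2-trimethylprop-1-en-1-amine, CH2Cl2, 0 °C to rt, concentrate; 13, LiN(SiMe3)2 (2.2 equiv), THF, −78 °C; add 21 in THF, −78 to 0 °C; then cold dilute HCl to pH 5
Reagents that add atoms: none
Why: Claisen-type C-acylation of a ketone lithium enolate with an aroyl chloride: the chloroenamine makes 21 without releasing HCl so that MOM and prenyl groups survive, the methyl ketone of 13 has only one enolization site, no aryne can form because both positions next to bromine are substituted, and the second equivalent of base stores the product as its diketonate.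

**Step 13**
Reactants: 23 the bromoaryl 1,3-diketone
Product: 24 2-[4-methoxy-3-(methoxymethoxy)-5-(3-methylbut-2-enyl)phenyl]-5,7-bis(methoxymethoxy)-8-(3-methylbut-2-enyl)chromen-4-one
Conditions: CuI (10 mol %), 1,10-phenanthroline (20 mol %), K2CO3, DMF, 100 °C
Reagents that add atoms: none
Why: Ullmann-type intramolecular O-arylation: the enolate oxygen on the ring B side of the 1-(2-bromoaryl)-1,3-diketone displaces the ortho-acyl-activated C8a bromide under monovalent copper catalysis, closing the six-membered ring C, a known flavone and chromone synthesis, while the other enolate oxygen could only form a four-membered ring.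

**Step 14**
Reactants: 24 the tris(MOM) flavone
Product: 25 5,7-dihydroxy-2-[3-hydroxy-4-methoxy-5-(3-methylbut-2-enyl)phenyl]-8-(3-methylbut-2-enyl)chromen-4-one (CNP0221799.0)
Conditions: 1.25 M HCl in MeOH, 40 °C, monitored closely
Reagents that add atoms: none
Why: Acid-catalysed acetal exchange with methanol removes all three MOM groups, a deprotection widely used on prenylated flavonoids, and mild acid strength, moderate temperature and close monitoring keep the 7-OH from adding to the 8-prenyl double bond.

**Compound list**
1 | methyl acetoacetate | COC(=O)CC(C)=O | starting material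
2 | prenyl bromide (1-bromo-3-methylbut-2-ene) | CC(C)=CCBr | starting material
3 | sodium lithium dianion of methyl acetoacetate | COC(=O)[CH-]C(=O)[CH2-].[Na+].[Li+] | intermediate
4 | methyl 7-methyl-3-oxooct-6-enoate | COC(=O)CC(=O)CCC=C(C)C | intermediate
5 | methyl (Z)-7-methyl-3-(trimethylsilyloxy)octa-2,6-dienoate | COC(=O)/C=C(\O[Si](C)(C)C)CCC=C(C)C | intermediate
6 | lithium dienolate of 5 | CO/C([O-])=C/C(O[Si](C)(C)C)=C/CC=C(C)C.[Li+] | intermediate
7 | (1Z,3Z)-1-methoxy-7-methyl-1,3-bis(trimethylsilyloxy)octa-1,3,6-triene | CO/C(O[Si](C)(C)C)=C/C(O[Si](C)(C)C)=C/CC=C(C)C | intermediate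
8 | but-3-yn-2-one | CC(=O)C#C | starting material
9 | 4-bromobut-3-yn-2-one | CC(=O)C#CBr | intermediate
10 | 1-[2-bromo-6-methoxy-3-(3-methylbut-2-enyl)-4,6-bis(trimethylsilyloxy)cyclohexa-1,4-dien-1-yl]ethanone, racemic, OMe cis to prenyl, one enantiomer drawn | CO[C@@]1(O[Si](C)(C)C)C=C(O[Si](C)(C)C)[C@@H](CC=C(C)C)C(Br)=C1C(C)=O | intermediate
11 | 1-[2-bromo-6-hydroxy-3-(3-methylbut-2-enyl)-4-(trimethylsilyloxy)phenyl]ethanone | CC(=O)c1c(O)cc(O[Si](C)(C)C)c(CC=C(C)C)c1Br | intermediate
12 | 1-[2-bromo-4,6-dihydroxy-3-(3-methylbut-2-enyl)phenyl]ethanone | CC(=O)c1c(O)cc(O)c(CC=C(C)C)c1Br | intermediate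
13 | 1-[2-bromo-4,6-bis(methoxymethoxy)-3-(3-methylbut-2-enyl)phenyl]ethanone | CC(=O)c1c(OCOC)cc(OCOC)c(CC=C(C)C)c1Br | intermediate
14 | 5-bromovanillin | COc1cc(C=O)cc(Br)c1O | starting material
15 | 3-bromo-4,5-dihydroxybenzaldehyde | O=Cc1cc(O)c(O)c(Br)c1 | intermediate
16 | 3-bromo-5-hydroxy-4-methoxybenzaldehyde | COc1c(O)cc(C=O)cc1Br | intermediate
17 | 3-bromo-4-methoxy-5-(methoxymethoxy)benzaldehyde | COCOc1cc(C=O)cc(Br)c1OC | intermediate
18 | tributyl(3-methylbut-2-enyl)stannane | CCCC[Sn](CCCC)(CCCC)CC=C(C)C | starting material
19 | 4-methoxy-3-(methoxymethoxy)-5-(3-methylbut-2-enyl)benzaldehyde | COCOc1cc(C=O)cc(CC=C(C)C)c1OC | intermediate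
20 | 4-methoxy-3-(methoxymethoxy)-5-(3-methylbut-2-enyl)benzoic acid | COCOc1cc(C(=O)O)cc(CC=C(C)C)c1OC | intermediate
21 | 4-methoxy-3-(methoxymethoxy)-5-(3-methylbut-2-enyl)benzoyl chloride | COCOc1cc(C(=O)Cl)cc(CC=C(C)C)c1OC | intermediate
22 | lithium enolate of 13 | [Li+].C=C([O-])c1c(OCOC)cc(OCOC)c(CC=C(C)C)c1Br | intermediate
23 | 1-[2-bromo-4,6-bis(methoxymethoxy)-3-(3-methylbut-2-enyl)phenyl]-3-[4-methoxy-3-(methoxymethoxy)-5-(3-methylbut-2-enyl)phenyl]propane-1,3-dione (drawn as diketo tautomer) | COCOc1cc(C(=O)CC(=O)c2c(OCOC)cc(OCOC)c(CC=C(C)C)c2Br)cc(CC=C(C)C)c1OC | intermediate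
24 | 2-[4-methoxy-3-(methoxymethoxy)-5-(3-methylbut-2-enyl)phenyl]-5,7-bis(methoxymethoxy)-8-(3-methylbut-2-enyl)chromen-4-one | COCOc1cc(-c2cc(=O)c3c(OCOC)cc(OCOC)c(CC=C(C)C)c3o2)cc(CC=C(C)C)c1OC | intermediate
25 | 5,7-dihydroxy-2-[3-hydroxy-4-methoxy-5-(3-methylbut-2-enyl)phenyl]-8-(3-methylbut-2-enyl)chromen-4-one (CNP0221799.0) | COc1c(O)cc(-c2cc(=O)c3c(O)cc(O)c(CC=C(C)C)c3o2)cc1CC=C(C)C | target

**Total step count:** 14.
**Longest linear sequence:** 8 steps (1, 2, 3, 5, 6, 12, 13, 14). The ring B branch 7-11 followed by 12-14 is equally long.

**Steps most likely to fail**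

**Step 5.**
- Risk: the diene terminus may add to the bromoynone in a stepwise conjugate fashion and expel bromide. Bromine may be transferred from the alkyne to the ketene acetal. The crowded C8-C8a bond may also form so slowly that the diene hydrolyses or oligomerizes first.
- Fallback: ring A is taken from the aromatic pool, with O1 present from the start.
- It sets out from prenyl bromide 2. Commercial 2,4,6-trihydroxyacetophenone is C-prenylated (aq KOH, 0 °C to rt) to 1-[2,4,6-trihydroxy-3-(3-methylbut-2-enyl)phenyl]ethanone F1.
- MOMCl (2.1 equiv) and i-Pr2NEt in CH2Cl2 should then cap the free 4-OH and the less hindered of the two chelated phenols. This gives 1-[2-hydroxy-4,6-bis(methoxymethoxy)-3-(3-methylbut-2-enyl)phenyl]ethanone F2, and the regioisomer is removed by chromatography.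
- F2 is then acylated with acid chloride 21 and ring-closed exactly as described under step 13 below. The route is rejoined at target 25.
- The price is the discrimination between two similar phenols, which the cycloaddition avoids.

**Step 13.**
- Risk: substitution at the C8a-Br bond, flanked on both sides, may be slow. Retro-Claisen cleavage of the diketone and protodebromination would then compete at the temperature required.
- Fallback: O1 is brought in as hydroxide before ring B is attached. Ring C is closed by cyclodehydration (O1-C2) instead of O-arylation (O1-C8a).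
- It sets out from bromoketone 13. Hydroxylation with KOH under zerovalent palladium catalysis (Pd2(dba)3, 2-di-tert-butylphosphino-2',4',6'-triisopropylbiphenyl, dioxane/H2O, 100 °C) should give the phenol F2 named above.
- Treatment with LiN(SiMe3)2 (3.2 equiv, THF, −78 °C) and acid chloride 21 gives 1-[2-hydroxy-4,6-bis(methoxymethoxy)-3-(3-methylbut-2-enyl)phenyl]-3-[4-methoxy-3-(methoxymethoxy)-5-(3-methylbut-2-enyl)phenyl]propane-1,3-dione F3.
- Methanolic HCl at 40 °C then closes ring C by cyclodehydration and removes the three MOM groups in the same flask, coming back at target 25.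

**Step 12.**
- Risk: O-acylation of the enolate, double acylation, proton exchange between product and enolate, or consumption of the acid chloride by the excess amide base may erode conversion.
- Fallback: the C2-C3 bond is made at the aldehyde oxidation level.
- It sets out from ketone 13 and aldehyde 19, so step 11 is skipped. An aldol addition (LiN(i-Pr)2, THF, −78 °C) gives racemic 1-[2-bromo-4,6-bis(methoxymethoxy)-3-(3-methylbut-2-enyl)phenyl]-3-hydroxy-3-[4-methoxy-3-(methoxymethoxy)-5-(3-methylbut-2-enyl)phenyl]propan-1-one F4.
- IBX (EtOAc, 75 °C) or buffered Dess-Martin periodinane should oxidize F4 to diketone 23, where the route is rejoined.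

**Further compounds**
F1 | step 5 | 1-[2,4,6-trihydroxy-3-(3-methylbut-2-enyl)phenyl]ethanone | CC(=O)c1c(O)cc(O)c(CC=C(C)C)c1O
F2 | step 5 | 1-[2-hydroxy-4,6-bis(methoxymethoxy)-3-(3-methylbut-2-enyl)phenyl]ethanone | CC(=O)c1c(OCOC)cc(OCOC)c(CC=C(C)C)c1O
F3 | step 13 | 1-[2-hydroxy-4,6-bis(methoxymethoxy)-3-(3-methylbut-2-enyl)phenyl]-3-[4-methoxy-3-(methoxymethoxy)-5-(3-methylbut-2-enyl)phenyl]propane-1,3-dione | COCOc1cc(C(=O)CC(=O)c2c(OCOC)cc(OCOC)c(CC=C(C)C)c2O)cc(CC=C(C)C)c1OC
F4 | step 12 | 1-[2-bromo-4,6-bis(methoxymethoxy)-3-(3-methylbut-2-enyl)phenyl]-3-hydroxy-3-[4-methoxy-3-(methoxymethoxy)-5-(3-methylbut-2-enyl)phenyl]propan-1-one, racemic, one enantiomer drawn | COCOc1cc([C@@H](O)CC(=O)c2c(OCOC)cc(OCOC)c(CC=C(C)C)c2Br)cc(CC=C(C)C)c1OC
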